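**Assumption:** the target has no stereocentres and no E/Z elements (each prenyl alkene ends in CMe₂), so "single enantiomer" does not apply. 1,2,3,4-Tetramethoxybenzene and methyl 2,4,6-trihydroxybenzoate are treated as commercial.

## Retrosynthetic overview
- Target ⇒ C5-O-methylation of the hydroquinone diaryl ether, then removal of the two ring-A benzyl groups.
- Hydroquinone ⇒ reduction of the 2-aryloxy-3-methoxyquinone. This quinone comes from phenoxide addition–elimination on symmetric 2,3-dimethoxy-5,6-diprenyl-benzoquinone. That substitution is the bold key step: it forms the hindered ether at the quinone oxidation level and needs no halide, boron or copper handle.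
- The quinone ⇐ CAN oxidation of 5,6-diprenyl-1,2,3,4-tetramethoxybenzene ⇐ two ortho-lithiation/Cu-prenylations of tetramethoxybenzene.
- No ring is constructed. Both arenes are pre-existing, and ring A is a protected phloroglucinate.

## Forward route

**Step 1**
Reactants: 1 (methyl 2,4,6-trihydroxybenzoate)
Product: 2 (methyl 2,4-bis(benzyloxy)-6-hydroxybenzoate)
Conditions: BnBr (2.1 equiv), K₂CO₃, acetone, reflux
Reagents that add atoms: benzyl bromide, BrCc1ccccc1
Why: Williamson etherification; the 4-OH and one of the two equivalent ester-flanked OH groups alkylate, while the last OH is chelated to the ester and resists alkylation. No stereocentres form.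

**Step 2**
Reactants: 3 (1,2,3,4-tetramethoxybenzene), 4 (prenyl bromide)
Product: 5 (1,2,3,4-tetramethoxy-5-prenylbenzene)
Conditions: n-BuLi, TMEDA, THF, 0 °C; then CuBr·SMe₂ (10 mol%), 4, –78 °C → rt
Reagents that add atoms: prenyl bromide, CC(C)=CCBr
Why: directed ortho-metalation (OMe-directed) followed by Cu-catalysed SN2 allylation, as in coenzyme Q syntheses; the two free positions are equivalent, so there is no regiochemical issue.

**Step 3**
Reactants: 5, 4
Product: 6 (1,2,3,4-tetramethoxy-5,6-bis(3-methylbut-2-enyl)benzene)
Conditions: n-BuLi (1.5 equiv), TMEDA, THF, 0 °C → rt; then CuBr·SMe₂ (10 mol%), 4 (1.5 equiv), –78 °C → rt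
Reagents that add atoms: prenyl bromide, CC(C)=CCBr
Why: the same DoM/Cu-allylation cycle at the only remaining C–H, which is activated by the neighbouring OMe. This gives the symmetric ortho-diprenyl core with no stereocentres.

**Step 4**
Reactants: 6
Product: 7 (2,3-dimethoxy-5,6-bis(3-methylbut-2-enyl)-1,4-benzoquinone)
Conditions: CAN (3 equiv), MeCN/H₂O 3:1, 0 °C, 10 min
Reagents that add atoms: water, O
Why: CAN oxidative demethylation of the para-dimethoxy pair to a quinone, as in ubiquinone syntheses where prenyl chains survive. The inner OMe groups remain as the vinylogous-ester handles.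

**Step 5**
Reactants: 7, 2
Product: 8 (2-aryloxy-3-methoxy-5,6-diprenyl-1,4-benzoquinone, Ar = 3,5-bis(benzyloxy)-2-(methoxycarbonyl)phenyl)
Conditions: Cs₂CO₃ (2 equiv), DMF, 50 °C, 12 h, N₂
Reagents that add atoms: none (2 is the reactant; MeOH is lost)
Why: Proposed new method: the aryloxide adds to the β-carbon of the vinylogous ester (C–OMe) and expels MeO⁻ (addition–elimination, SNV). The quinone has no free C–H, so only substitution can occur, and the two OMe groups are equivalent, so there is no regiochemical issue. The closest known reactions are amine/thiolate substitution on 2,3-dimethoxyquinones and aryloxide substitution on 2,3-dichloronaphthoquinone. No stereocentres form.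

**Step 6**
Reactants: 8
Product: 9 (hydroquinone: 2-aryloxy-3-methoxy-5,6-diprenylbenzene-1,4-diol)
Conditions: Na₂S₂O₄, THF/H₂O 1:1, rt, 15 min, then use immediately under N₂
Reagents that add atoms: none (adds H only)
Why: dithionite reduction of the quinone to the hydroquinone; the ester, benzyl ethers and prenyl alkenes are untouched.

**Step 7**
Reactants: 9
Product: 10 (ring-B C5-OMe, C2-OH diaryl ether)
Conditions: MeI (1.1 equiv), K₂CO₃ (1.0 equiv), acetone, 0 °C → rt, N₂
Reagents that add atoms: methyl iodide, CI
Why: Williamson mono-O-methylation. The C2-OH sits next to the bulky ortho-disubstituted aryloxy group and is H-bonded to the ring-A ester/ether oxygen, so the freer C5-OH, which sits next to the small OMe, reacts first (expected at least 3:1; the isomers are separable). No stereocentres form.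

**Step 8**
Reactants: 10
Product: 11 (4-methylhydroatrovirinone)
Conditions: BCl₃ (5 equiv), pentamethylbenzene (6 equiv), CH₂Cl₂, –78 °C, 40 min; quench with MeOH at –78 °C
Reagents that add atoms: none
Why: BCl₃ with a cation scavenger cleaves aryl benzyl ethers selectively at –78 °C. Prenyl alkenes, aryl methyl ethers and the methyl ester survive, and no stereocentres are involved.

## Compound list
1 | methyl 2,4,6-trihydroxybenzoate | COC(=O)c1c(O)cc(O)cc1O | starting material
2 | methyl 2,4-bis(benzyloxy)-6-hydroxybenzoate | COC(=O)c1c(O)cc(OCc2ccccc2)cc1OCc1ccccc1 | intermediate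
3 | 1,2,3,4-tetramethoxybenzene | COc1ccc(OC)c(OC)c1OC | starting material
4 | 1-bromo-3-methylbut-2-ene (prenyl bromide) | CC(C)=CCBr | starting material
5 | 1,2,3,4-tetramethoxy-5-(3-methylbut-2-enyl)benzene | COc1cc(CC=C(C)C)c(OC)c(OC)c1OC | intermediate
6 | 1,2,3,4-tetramethoxy-5,6-bis(3-methylbut-2-enyl)benzene | COc1c(OC)c(OC)c(CC=C(C)C)c(CC=C(C)C)c1OC | intermediate
7 | 2,3-dimethoxy-5,6-bis(3-methylbut-2-enyl)-1,4-benzoquinone | COC1=C(OC)C(=O)C(CC=C(C)C)=C(CC=C(C)C)C1=O | intermediate
8 | 2-[3,5-bis(benzyloxy)-2-(methoxycarbonyl)phenoxy]-3-methoxy-5,6-diprenyl-1,4-benzoquinone | COC1=C(Oc2cc(OCc3ccccc3)cc(OCc3ccccc3)c2C(=O)OC)C(=O)C(CC=C(C)C)=C(CC=C(C)C)C1=O | intermediate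
9 | hydroquinone of 8 (ring B: 1-OAr, 2-OH, 5-OH, 6-OMe) | COc1c(O)c(CC=C(C)C)c(CC=C(C)C)c(O)c1Oc1cc(OCc2ccccc2)cc(OCc2ccccc2)c1C(=O)OC | intermediate
10 | 5-O-methyl ether of 9 | COc1c(OC)c(CC=C(C)C)c(CC=C(C)C)c(O)c1Oc1cc(OCc2ccccc2)cc(OCc2ccccc2)c1C(=O)OC | intermediate
11 | 4-methylhydroatrovirinone | COC(=O)c1c(O)cc(O)cc1Oc1c(O)c(CC=C(C)C)c(CC=C(C)C)c(OC)c1OC | target

## Totals
Total steps: 8. Longest linear sequence: 7 (Steps 2–8).

## Three steps most likely to fail
1. **Step 5 (phenoxide SNV on the quinone).** The chelated, hindered phenoxide may be a poor nucleophile or may attack through carbon.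
   - Fallback: a depsidone route. Mono-methylate the hydroquinone from 7 to the 2,3,4-trimethoxy-5,6-diprenylphenol and acylate it with 2-fluoro-4,6-bis(benzyloxy)benzoyl chloride. Then do a BCl₃ ortho-demethylation and Cs₂CO₃ intramolecular SNAr to the depsidone, and open the lactone with NaOMe/MeOH. This forms the ether intramolecularly and fixes the regiochemistry by the tether.
2. **Step 7 (regioselective mono-methylation).** C2-OH versus C5-OH selectivity may be poor.
   - Fallback: desymmetrise through a quinone monoketal. Make the mono-allyl ether of the symmetric hydroquinone from 7 and oxidise it with PIDA in allyl alcohol to the bis(allyl) ketal dienone. Do the SNV with 2, which places the aryloxy group next to the ketal carbon, then reductively aromatise with Na₂S₂O₄. The C5-OH is then unique and is methylated with MeI, followed by Pd(0)/BCl₃ deprotection.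
3. **Step 3 (second ortho-lithiation/prenylation).** The site is hindered by the neighbouring prenyl group, and SN2′ coupling gives reverse-prenyl by-products.
   - Fallback: brominate 5 with NBS at C6, then do Br/Li exchange with t-BuLi and a Cu-mediated prenylation. This replaces C–H deprotonation with halogen–metal exchange as the way to make the aryl–metal species.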